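**Plan**
- Retrosynthesis: the ring B-side ketone of the 1,3-diketone is masked as a dioxolane, and the ring A pyran is opened at O1–C2 to an ortho-prenyl phenol. Ring A itself is then cut at C4a–C5 and C6–C7 (chromene numbering).
- Enabling feature: ring A is a resorcinol, with its two oxygens on C7 (OH) and C8a (pyran O), the acyl carbon on C6 and the pyran carbon on C4a. Diene carbons C1–C4 of a 4-prenyl 1-methoxy-1,3-bis(silyloxy)diene become C7, C8, C8a and C4a; the two alkyne carbons of a terminal ynone become C6 and C5. The linear pattern is therefore fixed by connectivity.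
- Forward order: ring B chromene from 4-hydroxyacetophenone, then chain extension to the ketal-masked ynone (steps 1–6). The diene comes from methyl acetoacetate and prenyl bromide (steps 7–9). Ring A is formed by Diels–Alder reaction and aromatisation (step 10), its pyran is closed with DDQ (step 11), and the ketal is removed (step 12).
- Stereochemistry: the target has no stereocentre. The only geometric requirement is the Z enol ether at C3=C4 of the diene, set in the γ-deprotonation of step 9; both pyran olefins are cis by ring size.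

Key step: step 10

Assumption: the target is drawn as the diketo tautomer and will exist largely as its chelated enol, which is the same compound. The geometries drawn at C2=C3 of 15 and at C1=C2 of 16 and 17 are the expected major forms and do not affect the outcome, because these carbons end up in the aromatic ring.

**Route**

Step 1
Reactants: 1 4-hydroxyacetophenone; 2 3-chloro-3-methylbut-1-yne
Product: 3 1-[4-(2-methylbut-3-yn-2-yloxy)phenyl]ethanone
Conditions: K2CO3, KI (cat.), acetone, reflux
Reagents that add atoms: none
Why: Williamson-type O-alkylation of the phenoxide by the tertiary propargylic chloride is the standard entry to aryl 1,1-dimethylpropargyl ethers, and the acetyl group is inert to carbonate.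

Step 2
Reactants: 3 1-[4-(2-methylbut-3-yn-2-yloxy)phenyl]ethanone
Product: 5 1-(2,2-dimethyl-2H-chromen-6-yl)ethanone, via ortho-allenyl phenol 4 (not isolated)
Conditions: PhNEt2, 190 °C
Reagents that add atoms: none
Why: Aryl propargyl Claisen rearrangement gives the ortho-allenyl phenol, which should pass by 1,5-hydrogen shift and 6π oxa-electrocyclisation to the 2,2-dimethylchromene; the para acetyl group makes both ortho positions equivalent, so only one chromene can form.

Step 3
Reactants: 5 1-(2,2-dimethyl-2H-chromen-6-yl)ethanone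
Product: 6 methyl 3-(2,2-dimethyl-2H-chromen-6-yl)-3-oxopropanoate
Conditions: NaH, (MeO)2CO, THF, reflux; cold 1 M HCl quench
Reagents that add atoms: dimethyl carbonate, COC(=O)OC
Why: Crossed Claisen condensation of the methyl ketone enolate with dimethyl carbonate, driven to completion by deprotonation of the β-keto ester as it forms.

Step 4
Reactants: 6 methyl 3-(2,2-dimethyl-2H-chromen-6-yl)-3-oxopropanoate
Product: 7 methyl 2-[2-(2,2-dimethyl-2H-chromen-6-yl)-1,3-dioxolan-2-yl]acetate
Conditions: (Me3SiOCH2)2, Me3SiOTf (cat.), CH2Cl2, −78 to −20 °C; pyridine quench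
Reagents that add atoms: 1,2-bis(trimethylsilyloxy)ethane, C[Si](C)(C)OCCO[Si](C)(C)C
Why: Noyori ketalisation is driven by formation of hexamethyldisiloxane and runs cold and water-free, which should spare the acid-sensitive chromene and the methyl ester.

Step 5
Reactants: 7 methyl 2-[2-(2,2-dimethyl-2H-chromen-6-yl)-1,3-dioxolan-2-yl]acetate
Product: 8 2-[2-(2,2-dimethyl-2H-chromen-6-yl)-1,3-dioxolan-2-yl]-N-methoxy-N-methylacetamide
Conditions: MeNH(OMe)·HCl, i-PrMgCl, THF, −20 to 0 °C
Reagents that add atoms: N,O-dimethylhydroxylamine hydrochloride, CNOC.Cl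
Why: Direct Weinreb amidation of the ester by the magnesium amide, a nucleophilic but weakly basic reagent, which at low temperature should limit α-deprotonation and β-elimination of a dioxolane oxygen.

Step 6
Reactants: 8 2-[2-(2,2-dimethyl-2H-chromen-6-yl)-1,3-dioxolan-2-yl]-N-methoxy-N-methylacetamide
Product: 10 1-[2-(2,2-dimethyl-2H-chromen-6-yl)-1,3-dioxolan-2-yl]but-3-yn-2-one, via magnesium hemiaminal chelate 9 (not isolated)
Conditions: HC≡CMgBr, THF, 0 °C; inverse quench into cold aq. KHSO4/Et2O
Reagents that add atoms: ethynylmagnesium bromide, C#C[Mg]Br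
Why: Weinreb ketone synthesis, in which the chelated tetrahedral adduct resists a second addition; the inverse acidic quench protonates the released amine before it can add to the terminal ynone.

Step 7
Reactants: 11 methyl acetoacetate; 12 prenyl bromide (1-bromo-3-methylbut-2-ene)
Product: 14 methyl 7-methyl-3-oxooct-6-enoate, via methyl acetoacetate dianion 13 (not isolated)
Conditions: NaH, THF, 0 °C; n-BuLi, 0 °C; then 12, 0 °C to rt; 1 M HCl quench
Reagents that add atoms: none
Why: Weiler dianion alkylation, in which the more reactive γ-carbanion of the dianion displaces bromide at the primary allylic carbon (SN2) and the α-position stays protected as the enolate.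

Step 8
Reactants: 14 methyl 7-methyl-3-oxooct-6-enoate
Product: 15 methyl (2E)-7-methyl-3-(trimethylsilyloxy)octa-2,6-dienoate
Conditions: Me3SiCl, Et3N, hexane, rt
Reagents that add atoms: chlorotrimethylsilane, C[Si](C)(C)Cl
Why: O-silylation of the enolised β-keto ester under soft-enolisation conditions, the usual first stage in making 1,3-bis(silyloxy)dienes from β-keto esters.

Step 9
Reactants: 15 methyl (2E)-7-methyl-3-(trimethylsilyloxy)octa-2,6-dienoate
Product: 17 (1Z,3Z)-1-methoxy-7-methyl-1,3-bis(trimethylsilyloxy)octa-1,3,6-triene, via lithium dienolate 16 (not isolated)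
Conditions: LiN(i-Pr)2, THF, −78 °C; Me3SiCl, −78 °C to rt; hexane, filtration, used crude
Reagents that add atoms: chlorotrimethylsilane, C[Si](C)(C)Cl
Why: Kinetic γ-deprotonation of the vinylogous ester and O-silylation of the extended dienolate give the silyl ketene acetal diene; the alkyl chain is expected to settle mainly anti to C2 (3Z), the geometry that leaves the s-cis conformer open.

Step 10
Reactants: 10 1-[2-(2,2-dimethyl-2H-chromen-6-yl)-1,3-dioxolan-2-yl]but-3-yn-2-one; 17 (1Z,3Z)-1-methoxy-7-methyl-1,3-bis(trimethylsilyloxy)octa-1,3,6-triene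
Product: 19 1-[2,4-dihydroxy-5-(3-methylbut-2-enyl)phenyl]-2-[2-(2,2-dimethyl-2H-chromen-6-yl)-1,3-dioxolan-2-yl]ethanone, via cyclohexa-1,4-diene cycloadduct 18 (not isolated)
Conditions: PhMe, rt to 80 °C (17 in excess); then Bu4NF, AcOH, THF, 0 °C
Reagents that add atoms: none
Why: This is a normal-electron-demand Diels–Alder reaction of an electron-rich 1-methoxy-1,3-bis(silyloxy)diene with an acetylenic ketone, the known route from such dienes and alkynyl carbonyl compounds to resorcinols: the prenyl-bearing terminus C4 of the diene, which carries the largest HOMO coefficient, should bond to the unsubstituted β-carbon of the ynone and the ketene acetal carbon C1 to the α-carbon, forming the ring A bonds C4a–C5 and C6–C7. Ring A closes as a six-membered carbocycle in a [4+2] cycloaddition (concerted but asynchronous; a stepwise Michael addition and ring closure would give the same connectivity) to the cyclohexa-1,4-diene 18. Buffered fluoride then removes both silyl groups, the hemiketal oxide at the former C1 expels methoxide, and the resulting cyclohexenedione tautomerises to the arene, so no oxidant is needed and the two transient sp3 centres of 18 disappear without leaving a stereocentre. The step needs regioselectivity and periselectivity: the first rests on the matched polarisation of the partners (oxygen donors on C1 and C3 of the diene, acyl group on the alkyne), the second on running thermally without a Lewis acid so that a formal [3+3] closure onto the ketone carbonyl does not compete. The 3Z enol ether keeps the prenyl-bearing carbon on the outside of the diene, and the dioxolane prevents the ynone from existing as an enolised 1,3-diketone that could close to a pyranone or protonate the diene.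

Step 11
Reactants: 19 1-[2,4-dihydroxy-5-(3-methylbut-2-enyl)phenyl]-2-[2-(2,2-dimethyl-2H-chromen-6-yl)-1,3-dioxolan-2-yl]ethanone
Product: 21 1-(7-hydroxy-2,2-dimethyl-2H-chromen-6-yl)-2-[2-(2,2-dimethyl-2H-chromen-6-yl)-1,3-dioxolan-2-yl]ethanone, via ortho-quinone methide 20 (not isolated)
Conditions: DDQ, benzene, reflux
Reagents that add atoms: none
Why: DDQ dehydrogenation of the ortho-prenyl phenol to the ortho-quinone methide and 6π oxa-electrocyclisation is the standard oxidative closure to 2,2-dimethylchromenes; only the C4 hydroxyl has a neighbouring prenyl group, while the C2 hydroxyl is tied up by hydrogen bonding to the ketone.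

Step 12
Reactants: 21 1-(7-hydroxy-2,2-dimethyl-2H-chromen-6-yl)-2-[2-(2,2-dimethyl-2H-chromen-6-yl)-1,3-dioxolan-2-yl]ethanone
Product: 22 Glyinflanin D, 1-(7-hydroxy-2,2-dimethyl-2H-chromen-6-yl)-3-(2,2-dimethyl-2H-chromen-6-yl)propane-1,3-dione
Conditions: 1 M HCl, THF, rt
Reagents that add atoms: water, O
Why: Acid-catalysed hydrolysis of the aryl dioxolane, assisted by the para oxygen of ring B, should proceed under conditions too mild to open either chromene or to cyclodehydrate the 2-hydroxyphenyl 1,3-diketone to a flavone.

**Compound list**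

1 | 4-hydroxyacetophenone | CC(=O)c1ccc(O)cc1 | starting material
2 | 3-chloro-3-methylbut-1-yne | CC(C)(Cl)C#C | starting material
3 | 1-[4-(2-methylbut-3-yn-2-yloxy)phenyl]ethanone | CC(=O)c1ccc(OC(C)(C)C#C)cc1 | intermediate
4 | 1-[4-hydroxy-3-(3-methylbuta-1,2-dienyl)phenyl]ethanone (ortho-allenyl phenol) | CC(=O)c1ccc(O)c(C=C=C(C)C)c1 | intermediate (not isolated)
5 | 1-(2,2-dimethyl-2H-chromen-6-yl)ethanone | CC(=O)c1ccc2OC(C)(C)C=Cc2c1 | intermediate
6 | methyl 3-(2,2-dimethyl-2H-chromen-6-yl)-3-oxopropanoate | COC(=O)CC(=O)c1ccc2OC(C)(C)C=Cc2c1 | intermediate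
7 | methyl 2-[2-(2,2-dimethyl-2H-chromen-6-yl)-1,3-dioxolan-2-yl]acetate | COC(=O)CC1(OCCO1)c1ccc2OC(C)(C)C=Cc2c1 | intermediate
8 | 2-[2-(2,2-dimethyl-2H-chromen-6-yl)-1,3-dioxolan-2-yl]-N-methoxy-N-methylacetamide | CON(C)C(=O)CC1(OCCO1)c1ccc2OC(C)(C)C=Cc2c1 | intermediate
9 | bromomagnesium alkoxide of the tetrahedral adduct of 8 with the ethynyl Grignard reagent (racemic hemiaminal chelate) | C#CC(O[Mg]Br)(N(C)OC)CC1(OCCO1)c1ccc2OC(C)(C)C=Cc2c1 | intermediate (not isolated)
10 | 1-[2-(2,2-dimethyl-2H-chromen-6-yl)-1,3-dioxolan-2-yl]but-3-yn-2-one | C#CC(=O)CC1(OCCO1)c1ccc2OC(C)(C)C=Cc2c1 | intermediate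
11 | methyl acetoacetate | CC(=O)CC(=O)OC | starting material
12 | prenyl bromide (1-bromo-3-methylbut-2-ene) | CC(C)=CCBr | starting material
13 | sodium lithium dianion of methyl acetoacetate (deprotonated at C2 and C4) | [Na+].[Li+].[CH2-]C(=O)[CH-]C(=O)OC | intermediate (not isolated)
14 | methyl 7-methyl-3-oxooct-6-enoate | COC(=O)CC(=O)CCC=C(C)C | intermediate
15 | methyl (2E)-7-methyl-3-(trimethylsilyloxy)octa-2,6-dienoate | COC(=O)/C=C(/O[Si](C)(C)C)CCC=C(C)C | intermediate
16 | lithium dienolate of 15 (lithium 1-methoxy-7-methyl-3-(trimethylsilyloxy)octa-1,3,6-trien-1-olate, C3=C4 Z) | CO/C(O[Li])=C/C(O[Si](C)(C)C)=C/CC=C(C)C | intermediate (not isolated)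
17 | (1Z,3Z)-1-methoxy-7-methyl-1,3-bis(trimethylsilyloxy)octa-1,3,6-triene | CO/C(O[Si](C)(C)C)=C/C(O[Si](C)(C)C)=C/CC=C(C)C | intermediate
18 | 1-[6-methoxy-3-(3-methylbut-2-enyl)-4,6-bis(trimethylsilyloxy)cyclohexa-1,4-dien-1-yl]-2-[2-(2,2-dimethyl-2H-chromen-6-yl)-1,3-dioxolan-2-yl]ethanone (mixture of diastereomers, both sp3 centres lost on aromatisation) | COC1(O[Si](C)(C)C)C=C(O[Si](C)(C)C)C(CC=C(C)C)C=C1C(=O)CC1(OCCO1)c1ccc2OC(C)(C)C=Cc2c1 | intermediate (not isolated)
19 | 1-[2,4-dihydroxy-5-(3-methylbut-2-enyl)phenyl]-2-[2-(2,2-dimethyl-2H-chromen-6-yl)-1,3-dioxolan-2-yl]ethanone | CC(C)=CCc1cc(C(=O)CC2(OCCO2)c2ccc3OC(C)(C)C=Cc3c2)c(O)cc1O | intermediate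
20 | ortho-quinone methide of 19 (C4 carbonyl, exocyclic 3-methylbuta-1,3-dienylidene unit at C5, Z about the exocyclic bond) | CC(C)=C/C=C1/C=C(C(=O)CC2(OCCO2)c2ccc3OC(C)(C)C=Cc3c2)C(O)=CC1=O | intermediate (not isolated)
21 | 1-(7-hydroxy-2,2-dimethyl-2H-chromen-6-yl)-2-[2-(2,2-dimethyl-2H-chromen-6-yl)-1,3-dioxolan-2-yl]ethanone | CC1(C)C=Cc2cc(C(=O)CC3(OCCO3)c3ccc4OC(C)(C)C=Cc4c3)c(O)cc2O1 | intermediate
22 | Glyinflanin D | CC1(C)C=Cc2cc(C(=O)CC(=O)c3cc4c(cc3O)OC(C)(C)C=C4)ccc2O1 | target

**Step count and risks**

Total step count: 12. Longest linear sequence: 9 steps (steps 1–6, then 10–12); the diene branch contributes steps 7–9.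

Steps most likely to fail:

1. Step 10. The cycloaddition may be outrun by ring opening of the dioxolane in the β-ketal ynone (β-elimination to a hydroxyethyl enol ether) or by oligomerisation of the terminal ynone. The hindered 4-substituted diene may also stop at an open-chain Michael adduct, or the adduct may lose silanol instead of methanol on heating. The fallback keeps the benzannulation but moves the assembly of the diketone to after ring A formation; it sets out from diene 17 and chloride 2 and rejoins the route at 22. Diene 17 is combined with commercial but-3-yn-2-one under the same thermal and fluoride protocol to give 1-[2,4-dihydroxy-5-(3-methylbut-2-enyl)phenyl]ethanone F1, and DDQ in refluxing benzene closes the pyran to 1-(7-hydroxy-2,2-dimethyl-2H-chromen-6-yl)ethanone F2. In parallel, commercial methyl 4-hydroxybenzoate is alkylated with 2 (K2CO3, KI, acetone) to methyl 4-(2-methylbut-3-yn-2-yloxy)benzoate F3, which on heating in N,N-diethylaniline gives methyl 2,2-dimethyl-2H-chromene-6-carboxylate F4. A crossed Claisen condensation of the dianion of F2 with F4 (NaH, THF, reflux) then delivers 22 directly, with no ketal needed.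

2. Step 6. The liberated N,O-dimethylhydroxylamine may add in conjugate fashion to the terminal ynone during the quench, or the Grignard reagent may deprotonate the α-methylene and trigger opening of the dioxolane instead of adding to the amide. The fallback changes the oxidation level; it sets out from ester 7 and rejoins at 10. Reduction with i-Bu2AlH in CH2Cl2 at −78 °C gives 2-[2-(2,2-dimethyl-2H-chromen-6-yl)-1,3-dioxolan-2-yl]acetaldehyde F5. Addition of HC≡CMgBr gives racemic 1-[2-(2,2-dimethyl-2H-chromen-6-yl)-1,3-dioxolan-2-yl]but-3-yn-2-ol F6, and oxidation of this propargylic alcohol with MnO2 in CH2Cl2 gives 10 under neutral, amine-free conditions.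

3. Step 4. Ketalisation of the conjugated and largely enolised aryl β-keto ester may stall, or the silyl triflate may ionise the chromene before the ketone reacts. The fallback builds the ketal under basic conditions; it sets out from β-keto ester 6 and rejoins at 7. Treatment with LiN(SiMe3)2 and triflic anhydride gives methyl (2Z)-3-(2,2-dimethyl-2H-chromen-6-yl)-3-(trifluoromethylsulfonyloxy)prop-2-enoate F7. A second equivalent of LiN(SiMe3)2 effects anti elimination to methyl 3-(2,2-dimethyl-2H-chromen-6-yl)prop-2-ynoate F8. Double conjugate addition of ethylene glycol (NaH cat., THF) then gives the dioxolane 7.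

Further compounds
F1 | step 10 | 1-[2,4-dihydroxy-5-(3-methylbut-2-enyl)phenyl]ethanone | CC(=O)c1cc(CC=C(C)C)c(O)cc1O
F2 | step 10 | 1-(7-hydroxy-2,2-dimethyl-2H-chromen-6-yl)ethanone | CC(=O)c1cc2C=CC(C)(C)Oc2cc1O
F3 | step 10 | methyl 4-(2-methylbut-3-yn-2-yloxy)benzoate | COC(=O)c1ccc(OC(C)(C)C#C)cc1
F4 | step 10 | methyl 2,2-dimethyl-2H-chromene-6-carboxylate | COC(=O)c1ccc2OC(C)(C)C=Cc2c1
F5 | step 6 | 2-[2-(2,2-dimethyl-2H-chromen-6-yl)-1,3-dioxolan-2-yl]acetaldehyde | O=CCC1(OCCO1)c1ccc2OC(C)(C)C=Cc2c1
F6 | step 6 | 1-[2-(2,2-dimethyl-2H-chromen-6-yl)-1,3-dioxolan-2-yl]but-3-yn-2-ol (racemic) | C#CC(O)CC1(OCCO1)c1ccc2OC(C)(C)C=Cc2c1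
F7 | step 4 | methyl (2Z)-3-(2,2-dimethyl-2H-chromen-6-yl)-3-(trifluoromethylsulfonyloxy)prop-2-enoate | COC(=O)/C=C(\OS(=O)(=O)C(F)(F)F)c1ccc2OC(C)(C)C=Cc2c1
F8 | step 4 | methyl 3-(2,2-dimethyl-2H-chromen-6-yl)prop-2-ynoate | COC(=O)C#Cc1ccc2OC(C)(C)C=Cc2c1
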